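**Retrosynthetic overview**

- The target is unmasked last from the tris-benzyl, 5-O-methyl flavanone 14 by cleaving three aryl benzyl ethers and the peri 5-OMe group.
- Ring C of the flavanone is disconnected at C2–C3: a Rh(II)-carbenoid at C3 (from aryl diazomethyl ketone 13) inserts into a C–H bond of the OCH2 group that becomes C2. The B ring is thus carried as an "O-benzyl ether" on the A-ring oxygen O1 and stitched in.
- The enabling feature is that the future C2–H is α to the ring oxygen O1 and benzylic to the electron-rich 4-oxyphenyl B ring (a hydridic C–H), and sits 1,6 to C3 across C4–C4a–C8a–O1.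
- The C4 carbon enters late by formylation of the symmetric tetra-oxygenated A ring of 8, whose two free CH positions are equivalent; oxidation and diazomethane acylation then give 13.
- The diaryl ether comes from Ullmann coupling of hindered phenol 3 with 4′-iodoflavone 7. Ring order: flavone pyranone (step 3), then flavanone pyranone (step 8).

Key step: step 8

Remark: compounds 1, 2, 4 and 5 are taken as catalogue chemicals, and the sense of induction of the dirhodium catalyst in step 8 is treated as an experimental variable settled by the choice of catalyst antipode.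

**Route**

Step 1
Reactants: 1 2,6-dimethoxybenzene-1,4-diol; 2 1-(benzyloxy)-4-(chloromethyl)benzene
Product: 3 4-{[4-(benzyloxy)phenyl]methoxy}-2,6-dimethoxyphenol
Conditions: K2CO3 (1.05 equiv), DMF (degassed), rt, Ar
Reagents that add atoms: none
Why: Williamson etherification with one equivalent of halide should go to the 4-OH, which is the more acidic and unhindered hydroxyl, whereas the 1-OH is shielded and hydrogen-bonded by its two ortho-methoxy groups.

Step 2
Reactants: 4 1-[2,4-bis(benzyloxy)-6-hydroxyphenyl]ethan-1-one; 5 4-iodobenzaldehyde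
Product: 6 (E)-1-[2,4-bis(benzyloxy)-6-hydroxyphenyl]-3-(4-iodophenyl)prop-2-en-1-one
Conditions: KOH (50 % aq.), EtOH/THF, rt
Reagents that add atoms: none
Why: Claisen–Schmidt condensation of a methyl ketone with a non-enolisable aldehyde, with E1cB dehydration, should give the E-chalcone.

Step 3
Reactants: 6 the iodochalcone
Product: 7 5,7-bis(benzyloxy)-2-(4-iodophenyl)-4H-chromen-4-one
Conditions: I2 (5 mol %), DMSO, 120 °C
Reagents that add atoms: none
Why: Iodine-catalysed oxidative cyclisation of a 2′-hydroxychalcone (oxa-Michael closure, α-iodination, loss of HI, re-oxidation of HI by DMSO) should give the flavone and leave the aryl iodide and benzyl ethers untouched.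

Step 4
Reactants: 3 the hindered phenol; 7 the 4′-iodoflavone
Product: 8 5,7-bis(benzyloxy)-2-[4-(4-{[4-(benzyloxy)phenyl]methoxy}-2,6-dimethoxyphenoxy)phenyl]-4H-chromen-4-one
Conditions: CuI (10 mol %), picolinic acid (20 mol %), K3PO4 (2 equiv), DMSO, 90 °C, Ar
Reagents that add atoms: none
Why: Ullmann diaryl ether coupling with a Cu(I)/picolinate system suited to di-ortho-substituted, electron-rich phenols should work here because the iodide is activated by the para vinylogous acyl group and no enolisable ketone is present.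

Step 5
Reactants: 8 the diaryl ether flavone
Product: 10 6-{[4-(benzyloxy)phenyl]methoxy}-3-{4-[5,7-bis(benzyloxy)-4-oxo-4H-chromen-2-yl]phenoxy}-2,4-dimethoxybenzaldehyde, via aryl-iminium chloride 9 (not isolated)
Conditions: POCl3 (1.5 equiv), DMF/ClCH2CH2Cl, 0 °C → rt; then aq. NaOAc
Reagents that add atoms: N,N-dimethylformamide CN(C)C=O; water O
Why: Vilsmeier–Haack formylation should attack only the two equivalent CH positions of the tetra-oxygenated A ring (each ortho/para to three alkoxy groups), because the chromone ring is deactivated by its carbonyl, so one regioisomer results and the DMF-buffered medium should spare the acid-labile 4-(benzyloxy)benzyl ether.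

Step 6
Reactants: 10 the aldehyde
Product: 11 6-{[4-(benzyloxy)phenyl]methoxy}-3-{4-[5,7-bis(benzyloxy)-4-oxo-4H-chromen-2-yl]phenoxy}-2,4-dimethoxybenzoic acid
Conditions: NaClO2, NaH2PO4, 2-methylbut-2-ene, t-BuOH/THF/H2O, 0 °C → rt
Reagents that add atoms: sodium chlorite [Na+].[O-]Cl=O
Why: Pinnick oxidation is selective for the aldehyde, and the alkene scavenger should keep hypochlorous acid away from the electron-rich rings.

Step 7
Reactants: 11 the benzoic acid
Product: 13 2-diazo-1-(6-{[4-(benzyloxy)phenyl]methoxy}-3-{4-[5,7-bis(benzyloxy)-4-oxo-4H-chromen-2-yl]phenoxy}-2,4-dimethoxyphenyl)ethan-1-one, via acid chloride 12 (not isolated)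
Conditions: 1-chloro-N,N,2-trimethylprop-1-en-1-amine, CH2Cl2, 0 °C → rt; then CH2N2 (excess), Et2O/CH2Cl2, 0 °C
Reagents that add atoms: diazomethane C=[N+]=[N-]
Why: Acylation of diazomethane by an acid chloride (first stage of the Arndt–Eistert sequence) should give the diazomethyl ketone, with the chloride made under neutral conditions to protect the acid-labile benzylic ether and excess diazomethane consuming the HCl.

Step 8
Reactants: 13 the diazomethyl ketone
Product: 14 (2S)-2-[4-(benzyloxy)phenyl]-6-{4-[5,7-bis(benzyloxy)-4-oxo-4H-chromen-2-yl]phenoxy}-5,7-dimethoxy-2,3-dihydro-4H-chromen-4-one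
Conditions: Rh2(PTTL)4 (2 mol %; antipode chosen for 2S), CH2Cl2, 0 °C, slow addition of 13 at high dilution
Reagents that add atoms: none
Why: The dirhodium carboxylate should expel N2 from 13 to give an electrophilic α-oxo carbenoid at C3, which inserts into one benzylic C–H bond of the ArO–CH2–Ar′ group through a concerted, asynchronous, hydride-transfer-like three-centre transition state and so forms C2–C3. The closest known reaction type is the Rh(II)-carboxylate-catalysed intramolecular C–H insertion of 2-alkoxyaryl α-diazoketones next to the ether oxygen, which gives 2-substituted chroman-4-ones, including enantioselective variants with chiral carboxylate ligands. The pyranone ring C (O1–C2–C3–C4–C4a–C8a) closes by 1,6-C–H insertion, a six-membered closure in which four ring atoms are already held by the aryl ketone. C2 is the only new stereocentre and is set by catalyst control, the chiral phthalimido-tert-leucinate ligand sphere distinguishing the two enantiotopic benzylic hydrogens. The step needs insertion to win over oxonium-ylide formation at O1 with [1,2]-benzyl shift, over reaction at the 5-OMe group and over Büchner addition to the B ring. The substrate secures this because the C2–H bond is doubly activated (α-oxygen and a p-benzyloxyphenyl group stabilise the developing positive charge), the competing methoxy group offers only primary C–H bonds, and O1 is an aryl ether oxygen of low nucleophilicity; a carboxylate rather than a copper catalyst and slow addition further disfavour ylide and dimer pathways.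

Step 9
Reactants: 14 the protected flavanone
Product: 15 (2S)-6-[4-(5,7-dihydroxy-4-oxo-4H-chromen-2-yl)phenoxy]-5-hydroxy-2-(4-hydroxyphenyl)-7-methoxy-2,3-dihydro-4H-chromen-4-one (CNP0269971.1)
Conditions: BCl3 (1 M in CH2Cl2, excess), C6HMe5, CH2Cl2, −78 → 0 °C; MeOH quench, aq. NaHCO3
Reagents that add atoms: none
Why: BCl3 with pentamethylbenzene as a non-basic cation scavenger should cleave the three aryl benzyl ethers at low temperature and, through the C4=O chelate, only the peri 5-methoxy group, leaving the 7-OMe group and the diaryl ether intact, while low temperature and short contact are meant to keep the C2–O1 bond and the stereocentre intact.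

**Compound list**

1 | 2,6-dimethoxybenzene-1,4-diol | COc1cc(O)cc(OC)c1O | starting material
2 | 1-(benzyloxy)-4-(chloromethyl)benzene | ClCc1ccc(OCc2ccccc2)cc1 | starting material
3 | 4-{[4-(benzyloxy)phenyl]methoxy}-2,6-dimethoxyphenol | COc1cc(OCc2ccc(OCc3ccccc3)cc2)cc(OC)c1O | intermediate
4 | 1-[2,4-bis(benzyloxy)-6-hydroxyphenyl]ethan-1-one | CC(=O)c1c(O)cc(OCc2ccccc2)cc1OCc1ccccc1 | starting material
5 | 4-iodobenzaldehyde | O=Cc1ccc(I)cc1 | starting material
6 | (E)-1-[2,4-bis(benzyloxy)-6-hydroxyphenyl]-3-(4-iodophenyl)prop-2-en-1-one | O=C(/C=C/c1ccc(I)cc1)c1c(O)cc(OCc2ccccc2)cc1OCc1ccccc1 | intermediate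
7 | 5,7-bis(benzyloxy)-2-(4-iodophenyl)-4H-chromen-4-one | O=c1cc(-c2ccc(I)cc2)oc2cc(OCc3ccccc3)cc(OCc3ccccc3)c12 | intermediate
8 | 5,7-bis(benzyloxy)-2-[4-(4-{[4-(benzyloxy)phenyl]methoxy}-2,6-dimethoxyphenoxy)phenyl]-4H-chromen-4-one | COc1cc(OCc2ccc(OCc3ccccc3)cc2)cc(OC)c1Oc1ccc(-c2cc(=O)c3c(OCc4ccccc4)cc(OCc4ccccc4)cc3o2)cc1 | intermediate
9 | N-[(6-{[4-(benzyloxy)phenyl]methoxy}-3-{4-[5,7-bis(benzyloxy)-4-oxo-4H-chromen-2-yl]phenoxy}-2,4-dimethoxyphenyl)methylidene]-N-methylmethanaminium chloride | COc1cc(OCc2ccc(OCc3ccccc3)cc2)c(C=[N+](C)C)c(OC)c1Oc1ccc(-c2cc(=O)c3c(OCc4ccccc4)cc(OCc4ccccc4)cc3o2)cc1.[Cl-] | intermediate (not isolated)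
10 | 6-{[4-(benzyloxy)phenyl]methoxy}-3-{4-[5,7-bis(benzyloxy)-4-oxo-4H-chromen-2-yl]phenoxy}-2,4-dimethoxybenzaldehyde | COc1cc(OCc2ccc(OCc3ccccc3)cc2)c(C=O)c(OC)c1Oc1ccc(-c2cc(=O)c3c(OCc4ccccc4)cc(OCc4ccccc4)cc3o2)cc1 | intermediate
11 | 6-{[4-(benzyloxy)phenyl]methoxy}-3-{4-[5,7-bis(benzyloxy)-4-oxo-4H-chromen-2-yl]phenoxy}-2,4-dimethoxybenzoic acid | COc1cc(OCc2ccc(OCc3ccccc3)cc2)c(C(=O)O)c(OC)c1Oc1ccc(-c2cc(=O)c3c(OCc4ccccc4)cc(OCc4ccccc4)cc3o2)cc1 | intermediate
12 | 6-{[4-(benzyloxy)phenyl]methoxy}-3-{4-[5,7-bis(benzyloxy)-4-oxo-4H-chromen-2-yl]phenoxy}-2,4-dimethoxybenzoyl chloride | COc1cc(OCc2ccc(OCc3ccccc3)cc2)c(C(Cl)=O)c(OC)c1Oc1ccc(-c2cc(=O)c3c(OCc4ccccc4)cc(OCc4ccccc4)cc3o2)cc1 | intermediate (not isolated)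
13 | 2-diazo-1-(6-{[4-(benzyloxy)phenyl]methoxy}-3-{4-[5,7-bis(benzyloxy)-4-oxo-4H-chromen-2-yl]phenoxy}-2,4-dimethoxyphenyl)ethan-1-one | COc1cc(OCc2ccc(OCc3ccccc3)cc2)c(C(=O)C=[N+]=[N-])c(OC)c1Oc1ccc(-c2cc(=O)c3c(OCc4ccccc4)cc(OCc4ccccc4)cc3o2)cc1 | intermediate
14 | (2S)-2-[4-(benzyloxy)phenyl]-6-{4-[5,7-bis(benzyloxy)-4-oxo-4H-chromen-2-yl]phenoxy}-5,7-dimethoxy-2,3-dihydro-4H-chromen-4-one | COc1cc2c(c(OC)c1Oc1ccc(-c3cc(=O)c4c(OCc5ccccc5)cc(OCc5ccccc5)cc4o3)cc1)C(=O)C[C@@H](c1ccc(OCc3ccccc3)cc1)O2 | intermediate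
15 | (2S)-6-[4-(5,7-dihydroxy-4-oxo-4H-chromen-2-yl)phenoxy]-5-hydroxy-2-(4-hydroxyphenyl)-7-methoxy-2,3-dihydro-4H-chromen-4-one | COc1cc2c(c(O)c1Oc1ccc(-c3cc(=O)c4c(O)cc(O)cc4o3)cc1)C(=O)C[C@@H](c1ccc(O)cc1)O2 | target

**Step count and risks**

Total step count: 9. Longest linear sequence: 8 steps (steps 2–9, from 4 and 5).

Steps most likely to fail:

1. Step 8. The carbenoid may be diverted into oxonium-ylide formation at O1 with [1,2]-benzyl migration or into addition to the B-ring arene, and the two enantiotopic hydrogens may be discriminated insufficiently. The fallback sets out from 11 and comes back at 14. The acid is turned into acid chloride 12 as in step 7 and coupled with MeZnCl under Pd(PPh3)4 catalysis (Negishi acylation, THF, 0 °C → rt) to give the aryl methyl ketone F1. TFA/Et3SiH (CH2Cl2, 0 °C) removes only the 4-(benzyloxy)benzyl group and gives the 2′-hydroxyacetophenone F2. DMF dimethyl acetal (toluene, 90 °C) gives the enaminone F3, which cyclises in aq. HCl/CH2Cl2 to the chromone F4. Pd(TFA)2/(R)-t-BuPyOx-catalysed asymmetric conjugate addition of 4-(benzyloxy)phenylboronic acid (NH4PF6, H2O, ClCH2CH2Cl, 60 °C; ligand antipode chosen for 2S) then forms the C2–aryl bond and should give 14. The β,β-disubstituted flavone enone should not compete.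

2. Step 9. Lewis-acid-induced heterolysis of the benzylic C2–O1 bond (ring opening and reclosure) may erode the configuration, and the peri demethylation may stay incomplete. The fallback sets out from 14 and comes back at 15. Hydrogenolysis (H2, 1 atm, Pd/C, EtOAc/THF, rt) removes the three benzyl groups under neutral conditions and gives the 5-O-methyl triphenol F5. A chelation-assisted SN2 demethylation with MgI2·OEt2 (toluene/THF, rt to 40 °C) then frees the 5-OH without a boron halide.

3. Step 4. Slow ligand exchange of the di-ortho-substituted phenoxide at copper may lead to protodeiodination of 7 and oxidative loss of the electron-rich phenol. The fallback sets out from 3 and 4 and comes back at 8. SNAr of 3 with 4-fluorobenzaldehyde (K2CO3, DMF, 120 °C) gives the diaryl ether aldehyde F6. Claisen–Schmidt condensation with 4 (KOH, EtOH/THF, rt) gives the chalcone F7. Iodine-catalysed oxidative cyclisation (I2 5 mol %, DMSO, 120 °C) then gives 8.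

**Further compounds**

F1 | step 8 | 5,7-bis(benzyloxy)-2-[4-(3-acetyl-4-{[4-(benzyloxy)phenyl]methoxy}-2,6-dimethoxyphenoxy)phenyl]-4H-chromen-4-one | COc1cc(OCc2ccc(OCc3ccccc3)cc2)c(C(C)=O)c(OC)c1Oc1ccc(-c2cc(=O)c3c(OCc4ccccc4)cc(OCc4ccccc4)cc3o2)cc1
F2 | step 8 | 5,7-bis(benzyloxy)-2-[4-(3-acetyl-4-hydroxy-2,6-dimethoxyphenoxy)phenyl]-4H-chromen-4-one | COc1cc(O)c(C(C)=O)c(OC)c1Oc1ccc(-c2cc(=O)c3c(OCc4ccccc4)cc(OCc4ccccc4)cc3o2)cc1
F3 | step 8 | (E)-1-(3-{4-[5,7-bis(benzyloxy)-4-oxo-4H-chromen-2-yl]phenoxy}-6-hydroxy-2,4-dimethoxyphenyl)-3-(dimethylamino)prop-2-en-1-one | COc1cc(O)c(C(=O)/C=C/N(C)C)c(OC)c1Oc1ccc(-c2cc(=O)c3c(OCc4ccccc4)cc(OCc4ccccc4)cc3o2)cc1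
F4 | step 8 | 6-{4-[5,7-bis(benzyloxy)-4-oxo-4H-chromen-2-yl]phenoxy}-5,7-dimethoxy-4H-chromen-4-one | COc1cc2occc(=O)c2c(OC)c1Oc1ccc(-c2cc(=O)c3c(OCc4ccccc4)cc(OCc4ccccc4)cc3o2)cc1
F5 | step 9 | (2S)-6-[4-(5,7-dihydroxy-4-oxo-4H-chromen-2-yl)phenoxy]-2-(4-hydroxyphenyl)-5,7-dimethoxy-2,3-dihydro-4H-chromen-4-one | COc1cc2c(c(OC)c1Oc1ccc(-c3cc(=O)c4c(O)cc(O)cc4o3)cc1)C(=O)C[C@@H](c1ccc(O)cc1)O2
F6 | step 4 | 4-(4-{[4-(benzyloxy)phenyl]methoxy}-2,6-dimethoxyphenoxy)benzaldehyde | COc1cc(OCc2ccc(OCc3ccccc3)cc2)cc(OC)c1Oc1ccc(C=O)cc1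
F7 | step 4 | (E)-1-[2,4-bis(benzyloxy)-6-hydroxyphenyl]-3-[4-(4-{[4-(benzyloxy)phenyl]methoxy}-2,6-dimethoxyphenoxy)phenyl]prop-2-en-1-one | COc1cc(OCc2ccc(OCc3ccccc3)cc2)cc(OC)c1Oc1ccc(/C=C/C(=O)c2c(O)cc(OCc3ccccc3)cc2OCc2ccccc2)cc1
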